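The earlier runs and the new flask are simulated on assumed constants; scatter was added.

3 questions are put to this flask, and behind them stands a decision for the next run: keep the reagent charge and stop at 12 h, or add hours.

* part of the substrate gone at 12 h
* the single product standing at 12 h, as a percentage of the substrate charged
* the side product standing at 12 h, as a percentage of the substrate charged

| flask | substrate | reagent | remark | time |
|---|---|---|---|---|
| green | 0.11 M | 0.176 M | run made earlier |  |
| ochre | 0.24 M | 0.176 M | run made earlier |  |
| amber | 0.16 M | 0.35 M | run made earlier |  |
| flask | 0.16 M | 0.176 M |  | 12 h |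

| run | time / h | substrate / % | single product / % |
|---|---|---|---|
| green | 1.00 | 79.8 | 17.4 |
| green | 1.33 | 75.2 | 21.3 |
| green | 2.00 | 66.8 | 26.0 |
| green | 3.00 | 57.4 | 28.9 |
| green | 5.00 | 43.5 | 31.3 |
| green | 8.00 | 32.7 | 29.4 |
| green | 12.0 | 24.1 | 27.6 |
| ochre | 0.667 | 86.6 | 13.2 |
| ochre | 2.00 | 71.8 | 22.5 |
| ochre | 3.00 | 64.4 | 27.1 |
| ochre | 5.00 | 55.8 | 30.1 |
| ochre | 8.00 | 53.4 | 32.0 |
| ochre | 10.0 | 49.9 | 30.1 |
| ochre | 12.0 | 50.2 | 32.3 |
| amber | 1.00 | 66.6 | 27.4 |
| amber | 3.00 | 36.2 | 30.7 |
| amber | 6.00 | 19.7 | 25.7 |
| amber | 8.00 | 14.5 | 18.8 |
| amber | 12.0 | 7.8 | 16.1 |

(standard deviation of a reading: 1 percentage point)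

- what was read earlier has a scatter of 1 percentage point, one standard deviation

The ochre run points to a balance. Its substrate reads 53.4% at 8.00 h and 50.2% at 12.0 h, which raises the question of how much reagent, the limiting reagent there, has been used. If substrate gone and not standing as single product is counted as side product at two reagent each, the reagent bill per substrate charged is twice the conversion minus the single product. For ochre this bill is 67.3% against a charge of 73.3%.

Setting bill equal to charge and taking single product at the ochre reading gives 71.1% for this flask, the reagent ceiling: reagent per substrate charged plus standing single product, divided by 2. By the same bill, the green run has used 0.137 M of reagent at 12.0 h and the ochre run 0.162 M. With the same reagent charge and a substrate charge between theirs, this flask is reckoned here at a conversion of 58.8% to 66.6%. That range lies 4.5 percentage points to 12 points below the ceiling, which is the conversion that further hours have on offer by this bill, and on that reckoning the next run keeps its charge and stops at 12 h.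

The forecast, which held that the data “fit two consecutive steps”, gave 64% conversion, 30% single product and 34% side product. The flask gives 64.7%, 31.3% and 31.0%.

    crystals ⇌ by-product, rate k1*(cs1 - [by-product]) while solid is left; crystals form when [by-product] > cs1 (solubility = 0.0920 M, k = 0.0300 min⁻¹)
    reagent + bis adduct → tris adduct + by-product (k = 0.00190 M⁻¹ min⁻¹)
    reagent + single product → bis adduct + by-product (k = 0.0290 M⁻¹ min⁻¹)
    bis adduct → side product (k = 0.0110 min⁻¹)
    substrate + reagent → single product + by-product (k = 0.0220 M⁻¹ min⁻¹)
    reagent + tris adduct → tetra adduct + by-product (k = 0.0450 M⁻¹ min⁻¹)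

At 2.09 h single product was made 2.07 times as fast as it was used, and by 12.0 h that ratio stood at 0.857, so the crossing lay between, with single product passing through bis adduct to side product. At 12.0 h the flask stood 6.4 points below the ceiling of 71.1%, with 10% of its reagent left; at 120 h, with reagent at 0%, it shows 69.8% conversion, 30.1% single product and 39.3% side product.

In a neighbouring flask, charged like this one but with 0.044 M of reagent, the ceiling is at its highest when single product equals conversion, which makes it the reagent per substrate charged, 27.5%. That flask gives 22.1% conversion, 18.7% single product and 3.15% side product, with 7.45% of its reagent left.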